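The C9–C10 disconnection makes ring A (C1–C5, C10) a flat methyl 4-hydroxy-3-methylbenzoate that already holds the C1 oxygen, the C20 methyl on C10 and the C4 ester carbon. In one operation an iridium-catalysed asymmetric allylic dearomatization joins C9 to the phenol ortho carbon C10, closes ring B, sets the C9 and quaternary C10 stereocentres and turns the phenol into the C1 ketone. Its precursor is that phenol carrying at C5 a six-carbon chain (C6–C12) with a single (8S) silyloxy stereocentre, installed enantioselectively so that only one chair closure operates, and an (E)-allylic methyl carbonate at C9=C11–C12.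

Key step: step 9

Remark: ring atoms carry labdane numbers throughout; compounds 1, 4, 7 and 25 are taken as purchasable, and the antipodes of the amino alcohol (step 5) and of the phosphoramidite (step 9) are chosen from the accepted facial models of these catalysts (for step 9: C10, C8 and C11 clockwise at C9 when C9–H points away from the viewer).

Step 1
Reactants: 1 methyl 2,4-dihydroxy-3-methylbenzoate
Product: 2 methyl 2-hydroxy-3-methyl-4-(triisopropylsilyloxy)benzoate
Conditions: TIPSCl (1.05 equiv), imidazole, DMF, 0 °C to rt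
Reagents that add atoms: triisopropylsilyl chloride, CC(C)[Si](Cl)(C(C)C)C(C)C
Why: Silyl ether formation; the C2 hydroxyl is tied up in a hydrogen bond to the ester carbonyl and flanked by the methyl group, so only the para hydroxyl (the future C1 oxygen) should be silylated.

Step 2
Reactants: 2 methyl 2-hydroxy-3-methyl-4-(triisopropylsilyloxy)benzoate
Product: 3 methyl 3-methyl-2-(trifluoromethylsulfonyloxy)-4-(triisopropylsilyloxy)benzoate
Conditions: Tf2O, pyridine, CH2Cl2, 0 °C to rt
Reagents that add atoms: trifluoromethanesulfonic anhydride, O=S(=O)(OS(=O)(=O)C(F)(F)F)C(F)(F)F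
Why: O-Sulfonylation of the remaining chelated phenol gives the aryl triflate that marks the future C5 for cross-coupling.

Step 3
Reactants: 3 methyl 3-methyl-2-(trifluoromethylsulfonyloxy)-4-(triisopropylsilyloxy)benzoate; 4 [2-(1,3-dioxolan-2-yl)ethyl]zinc bromide (THF solution)
Product: 5 methyl 2-[2-(1,3-dioxolan-2-yl)ethyl]-3-methyl-4-(triisopropylsilyloxy)benzoate
Conditions: Pd(OAc)2 (3 mol%), SPhos (6 mol%), LiCl, THF/NMP, 60 °C
Reagents that add atoms: none
Why: Negishi coupling; a bulky biarylphosphine palladium catalyst should insert into the di-ortho-substituted triflate, and the base-free alkylzinc partner leaves the ester and the aryl silyl ether untouched while installing C6–C8 with C8 masked as an acetal.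

Step 4
Reactants: 5 methyl 2-[2-(1,3-dioxolan-2-yl)ethyl]-3-methyl-4-(triisopropylsilyloxy)benzoate
Product: 6 methyl 3-methyl-2-(3-oxopropyl)-4-(triisopropylsilyloxy)benzoate
Conditions: 2 M aq. HCl, THF, rt to 40 °C
Reagents that add atoms: water, O
Why: Acid-catalysed acetal hydrolysis frees the C8 aldehyde, while the aryl silyl ether and the methyl ester are stable to dilute aqueous acid.

Step 5
Reactants: 6 methyl 3-methyl-2-(3-oxopropyl)-4-(triisopropylsilyloxy)benzoate; 7 trimethyl(prop-2-ynyloxy)silane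
Product: 11 methyl 2-[(3S,4E)-3,6-dihydroxyhex-4-enyl]-3-methyl-4-(triisopropylsilyloxy)benzoate, via alkenylborane 8 (not isolated), via alkenylzinc 9 (not isolated), via trimethylsilyl ether 10 (not isolated)
Conditions: 7, Cy2BH (preformed), toluene, 0 °C to rt; Me2Zn, −78 °C; (+)-MIB [(2R)-3-exo-morpholinoisoborneol] (5 mol%), then 6, −20 to 0 °C; aq. NH4Cl; then citric acid, MeOH, rt
Reagents that add atoms: none
Why: Catalytic asymmetric alkenylzinc addition to an aldehyde: syn-hydroboration of the alkyne fixes the E geometry of C9=C11, boron-to-zinc exchange gives 9, and the zinc amino alkoxide of the (2R) ligand is expected to deliver the alkenyl group to the Re face of the aldehyde through the usual bimetallic transition state and so set (8S), after which mild acid removes the trimethylsilyl group.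

Step 6
Reactants: 11 methyl 2-[(3S,4E)-3,6-dihydroxyhex-4-enyl]-3-methyl-4-(triisopropylsilyloxy)benzoate
Product: 12 methyl 2-[(3S,4E)-3-hydroxy-6-(methoxycarbonyloxy)hex-4-enyl]-3-methyl-4-(triisopropylsilyloxy)benzoate
Conditions: ClCO2Me (1.05 equiv), pyridine, CH2Cl2, −40 to −10 °C
Reagents that add atoms: methyl chloroformate, COC(=O)Cl
Why: Chemoselective O-acylation (carbonate formation) of the unhindered primary allylic hydroxyl at C12 over the secondary C8 hydroxyl at low temperature.

Step 7
Reactants: 12 methyl 2-[(3S,4E)-3-hydroxy-6-(methoxycarbonyloxy)hex-4-enyl]-3-methyl-4-(triisopropylsilyloxy)benzoate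
Product: 13 methyl 2-[(3S,4E)-3-(tert-butyldimethylsilyloxy)-6-(methoxycarbonyloxy)hex-4-enyl]-3-methyl-4-(triisopropylsilyloxy)benzoate
Conditions: TBSCl, imidazole, DMF, rt
Reagents that add atoms: tert-butyldimethylsilyl chloride, CC(C)(C)[Si](C)(C)Cl
Why: Silyl ether formation at the secondary C8 hydroxyl; the carbonate and the ester are inert to TBSCl and imidazole.

Step 8
Reactants: 13 methyl 2-[(3S,4E)-3-(tert-butyldimethylsilyloxy)-6-(methoxycarbonyloxy)hex-4-enyl]-3-methyl-4-(triisopropylsilyloxy)benzoate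
Product: 14 methyl 2-[(3S,4E)-3-(tert-butyldimethylsilyloxy)-6-(methoxycarbonyloxy)hex-4-enyl]-4-hydroxy-3-methylbenzoate
Conditions: KHF2 (2.5 equiv), MeOH, rt
Reagents that add atoms: none
Why: Fluoride-mediated desilylation that should be selective for the aryl silyl ether, because the ester-stabilised phenoxide is a far better leaving group than a secondary alkoxide, and that leaves the allylic carbonate intact under near-neutral conditions.

Step 9
Reactants: 14 methyl 2-[(3S,4E)-3-(tert-butyldimethylsilyloxy)-6-(methoxycarbonyloxy)hex-4-enyl]-4-hydroxy-3-methylbenzoate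
Product: 15 methyl (4aS,5S,6S)-6-(tert-butyldimethylsilyloxy)-5-ethenyl-4a-methyl-4-oxo-4,4a,5,6,7,8-hexahydronaphthalene-1-carboxylate
Conditions: [Ir(cod)Cl]2 (4 mol%), (Ra,R,R)-BINOL-derived N,N-bis(1-phenylethyl)phosphoramidite (8 mol%), pre-activated with n-PrNH2 (THF, 50 °C, then evaporated); Cs2CO3 (1 equiv), THF (0.02 M), 50 °C; product used at once
Reagents that add atoms: none
Why: The cyclometalated monovalent iridium phosphoramidite complex ionises the linear carbonate (loss of CO2 and methoxide) to a trivalent iridium allyl complex, and the phenoxide attacks its substituted terminus C9 through the ortho carbon C10 on the face opposite the metal, so that C9–C10 forms and the arene becomes the C1 ketone of a 2,4-dienone. The closest known reaction type is the iridium-catalysed intramolecular asymmetric allylic dearomatization of phenols. Ring B closes in a 6-exo mode with C11=C12 left outside the ring as the vinyl group; attack at C12 would need an eight-membered ring. C9 is set by the ligand, which fixes the allyl face that carries the metal, and C10 follows from a chair-like closure in which the allyl unit and the (8S) silyloxy group are equatorial and C20 is axial, which places vinyl and methyl cis. The step needs C-alkylation at C10 rather than at C4 or at oxygen: attack at C4 would put the ester on an sp3 carbon and break the phenoxide-to-ester conjugation that attack at C10 keeps, while O-allylation would need a medium ring and its intermolecular form is suppressed by dilution. A single C8 epimer is used because a C8 mixture would cyclise through matched and mismatched transition states and lower the optical purity once C8 becomes a ketone.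

Step 10
Reactants: 15 methyl (4aS,5S,6S)-6-(tert-butyldimethylsilyloxy)-5-ethenyl-4a-methyl-4-oxo-4,4a,5,6,7,8-hexahydronaphthalene-1-carboxylate
Product: 16 methyl (4aS,5S,6S)-6-(tert-butyldimethylsilyloxy)-5-ethenyl-4a-methyl-4-oxo-2,3,4,4a,5,6,7,8-octahydronaphthalene-1-carboxylate
Conditions: Cu(OAc)2·H2O (5 mol%), 1,2-bis(diphenylphosphino)benzene (5 mol%), (EtO)2MeSiH (1.5 equiv), t-BuOH (2 equiv), toluene, 0 °C to rt
Reagents that add atoms: none
Why: Copper hydride conjugate reduction: hydride should go to the unhindered β-carbon C3 of the enone and not to the fully substituted C5, and the catalyst ignores the isolated vinyl group and the tetrasubstituted enoate, so only C2=C3 is saturated.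

Step 11
Reactants: 16 methyl (4aS,5S,6S)-6-(tert-butyldimethylsilyloxy)-5-ethenyl-4a-methyl-4-oxo-2,3,4,4a,5,6,7,8-octahydronaphthalene-1-carboxylate
Product: 17 methyl (4S,4aS,5S,6S)-6-(tert-butyldimethylsilyloxy)-5-ethenyl-4-hydroxy-4a-methyl-2,3,4,4a,5,6,7,8-octahydronaphthalene-1-carboxylate
Conditions: NaBH4, MeOH, −20 to 0 °C
Reagents that add atoms: none
Why: Ketone reduction by NaBH4: hydride should add axially to C1 from the face opposite the axial C20 methyl on the neighbouring C10, as in related angular-methyl octalones, giving the equatorial C1 alcohol cis to C20, while the enoate is inert.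

Step 12
Reactants: 17 methyl (4S,4aS,5S,6S)-6-(tert-butyldimethylsilyloxy)-5-ethenyl-4-hydroxy-4a-methyl-2,3,4,4a,5,6,7,8-octahydronaphthalene-1-carboxylate
Product: 19 methyl (1R,4S,4aR,5S,6S,8aS)-6-(tert-butyldimethylsilyloxy)-5-ethenyl-4-hydroxy-1,4a-dimethyldecahydronaphthalene-1-carboxylate, via dilithium enolate 18 (not isolated)
Conditions: Li (2.5 equiv), NH3/THF, −78 °C; MeI (excess), −78 to −33 °C; NH4Cl
Reagents that add atoms: iodomethane, CI
Why: Dissolving-metal reductive alkylation of the α,β-unsaturated ester: the C1 hydroxyl supplies the one proton needed, protonation at C5 should occur anti to the axial C20 methyl to give the trans ring fusion, and MeI then attacks the exocyclic enolate at C4 from the face remote from C20, which leaves the new methyl equatorial and the ester axial, cis to C20.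

Step 13
Reactants: 19 methyl (1R,4S,4aR,5S,6S,8aS)-6-(tert-butyldimethylsilyloxy)-5-ethenyl-4-hydroxy-1,4a-dimethyldecahydronaphthalene-1-carboxylate
Product: 20 methyl (1R,4S,4aR,5S,6S,8aS)-4-acetoxy-6-(tert-butyldimethylsilyloxy)-5-ethenyl-1,4a-dimethyldecahydronaphthalene-1-carboxylate
Conditions: Ac2O, DMAP, pyridine, 40 °C
Reagents that add atoms: acetic anhydride, CC(=O)OC(C)=O
Why: DMAP-catalysed acetylation of the hindered equatorial C1 hydroxyl, the only free hydroxyl in the molecule.

Step 14
Reactants: 20 methyl (1R,4S,4aR,5S,6S,8aS)-4-acetoxy-6-(tert-butyldimethylsilyloxy)-5-ethenyl-1,4a-dimethyldecahydronaphthalene-1-carboxylate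
Product: 22 methyl (1R,4S,4aR,5S,6S,8aS)-4-acetoxy-6-(tert-butyldimethylsilyloxy)-5-(2-hydroxyethyl)-1,4a-dimethyldecahydronaphthalene-1-carboxylate, via alkylborane 21 (not isolated)
Conditions: 9-BBN (3 equiv), THF, 60 °C; then aq. NaOAc, H2O2 (30%), 0 °C to rt
Reagents that add atoms: hydrogen peroxide, OO
Why: Anti-Markovnikov hydroboration–oxidation: 9-BBN places boron on the terminal C12 of the vinyl group and does not reduce esters, and the buffered peroxide oxidation spares the acetate.

Step 15
Reactants: 22 methyl (1R,4S,4aR,5S,6S,8aS)-4-acetoxy-6-(tert-butyldimethylsilyloxy)-5-(2-hydroxyethyl)-1,4a-dimethyldecahydronaphthalene-1-carboxylate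
Product: 23 methyl (1R,4S,4aR,5S,6S,8aS)-4-acetoxy-6-hydroxy-5-(2-hydroxyethyl)-1,4a-dimethyldecahydronaphthalene-1-carboxylate
Conditions: HF·pyridine, pyridine, THF, 0 °C to rt
Reagents that add atoms: none
Why: Acidic fluoride desilylation should remove the C8 silyl ether without cleavage or migration of the C1 acetate.

Step 16
Reactants: 23 methyl (1R,4S,4aR,5S,6S,8aS)-4-acetoxy-6-hydroxy-5-(2-hydroxyethyl)-1,4a-dimethyldecahydronaphthalene-1-carboxylate
Product: 24 methyl (1R,4S,4aR,5S,8aS)-4-acetoxy-1,4a-dimethyl-6-oxo-5-(2-oxoethyl)decahydronaphthalene-1-carboxylate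
Conditions: Dess–Martin periodinane (3 equiv), NaHCO3, CH2Cl2, rt; crude product used directly
Reagents that add atoms: none
Why: Dess–Martin oxidation converts both hydroxyls at once (C8 ketone, C12 aldehyde) under buffered neutral conditions that should not enolise C9; the C8 stereocentre, having done its work, disappears here.

Step 17
Reactants: 24 methyl (1R,4S,4aR,5S,8aS)-4-acetoxy-1,4a-dimethyl-6-oxo-5-(2-oxoethyl)decahydronaphthalene-1-carboxylate; 25 2-(triphenyl-λ5-phosphanylidene)propanal
Product: 26 methyl (1R,4S,4aR,5S,8aS)-4-acetoxy-1,4a-dimethyl-5-[(2E)-3-methyl-4-oxobut-2-enyl]-6-oxodecahydronaphthalene-1-carboxylate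
Conditions: toluene, 90 °C
Reagents that add atoms: none
Why: Wittig olefination with a formyl-stabilised ylide, which reacts with the aldehyde and not with the hindered ketone and should give the (E)-trisubstituted C12=C13 enal.

Step 18
Reactants: 26 methyl (1R,4S,4aR,5S,8aS)-4-acetoxy-1,4a-dimethyl-5-[(2E)-3-methyl-4-oxobut-2-enyl]-6-oxodecahydronaphthalene-1-carboxylate
Product: 27 methyl (1R,4S,4aS,5R,8aS)-4-acetoxy-1,4a-dimethyl-6-methylidene-5-[(2E)-3-methylpenta-2,4-dienyl]decahydronaphthalene-1-carboxylate (CNP0235031.1)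
Conditions: Zn, CH2Br2, TiCl4 (reagent preformed in THF), CH2Cl2, 0 °C to rt
Reagents that add atoms: dibromomethane, BrCBr
Why: Lombardo–Takai methylenation: the non-basic gem-dimetallic reagent should convert the C8 ketone and the C14 aldehyde into the C8=C17 and C14=C15 methylidenes in one operation without epimerising C9 or touching the acetate and the methyl ester.

Compound list
1 | methyl 2,4-dihydroxy-3-methylbenzoate | COC(=O)c1ccc(O)c(C)c1O | starting material
2 | methyl 2-hydroxy-3-methyl-4-(triisopropylsilyloxy)benzoate | COC(=O)c1ccc(O[Si](C(C)C)(C(C)C)C(C)C)c(C)c1O | intermediate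
3 | methyl 3-methyl-2-(trifluoromethylsulfonyloxy)-4-(triisopropylsilyloxy)benzoate | COC(=O)c1ccc(O[Si](C(C)C)(C(C)C)C(C)C)c(C)c1OS(=O)(=O)C(F)(F)F | intermediate
4 | [2-(1,3-dioxolan-2-yl)ethyl]zinc bromide | Br[Zn]CCC1OCCO1 | starting material
5 | methyl 2-[2-(1,3-dioxolan-2-yl)ethyl]-3-methyl-4-(triisopropylsilyloxy)benzoate | COC(=O)c1ccc(O[Si](C(C)C)(C(C)C)C(C)C)c(C)c1CCC1OCCO1 | intermediate
6 | methyl 3-methyl-2-(3-oxopropyl)-4-(triisopropylsilyloxy)benzoate | COC(=O)c1ccc(O[Si](C(C)C)(C(C)C)C(C)C)c(C)c1CCC=O | intermediate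
7 | trimethyl(prop-2-ynyloxy)silane | C#CCO[Si](C)(C)C | starting material
8 | dicyclohexyl[(E)-3-(trimethylsilyloxy)prop-1-enyl]borane | C[Si](C)(C)OC/C=C/B(C1CCCCC1)C1CCCCC1 | intermediate (not isolated)
9 | methyl[(E)-3-(trimethylsilyloxy)prop-1-enyl]zinc | C[Zn]/C=C/CO[Si](C)(C)C | intermediate (not isolated)
10 | methyl 2-[(3S,4E)-3-hydroxy-6-(trimethylsilyloxy)hex-4-enyl]-3-methyl-4-(triisopropylsilyloxy)benzoate | COC(=O)c1ccc(O[Si](C(C)C)(C(C)C)C(C)C)c(C)c1CC[C@H](O)/C=C/CO[Si](C)(C)C | intermediate (not isolated)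
11 | methyl 2-[(3S,4E)-3,6-dihydroxyhex-4-enyl]-3-methyl-4-(triisopropylsilyloxy)benzoate | COC(=O)c1ccc(O[Si](C(C)C)(C(C)C)C(C)C)c(C)c1CC[C@H](O)/C=C/CO | intermediate
12 | methyl 2-[(3S,4E)-3-hydroxy-6-(methoxycarbonyloxy)hex-4-enyl]-3-methyl-4-(triisopropylsilyloxy)benzoate | COC(=O)c1ccc(O[Si](C(C)C)(C(C)C)C(C)C)c(C)c1CC[C@H](O)/C=C/COC(=O)OC | intermediate
13 | methyl 2-[(3S,4E)-3-(tert-butyldimethylsilyloxy)-6-(methoxycarbonyloxy)hex-4-enyl]-3-methyl-4-(triisopropylsilyloxy)benzoate | COC(=O)c1ccc(O[Si](C(C)C)(C(C)C)C(C)C)c(C)c1CC[C@H](O[Si](C)(C)C(C)(C)C)/C=C/COC(=O)OC | intermediate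
14 | methyl 2-[(3S,4E)-3-(tert-butyldimethylsilyloxy)-6-(methoxycarbonyloxy)hex-4-enyl]-4-hydroxy-3-methylbenzoate (key-step precursor) | COC(=O)c1ccc(O)c(C)c1CC[C@H](O[Si](C)(C)C(C)(C)C)/C=C/COC(=O)OC | intermediate
15 | methyl (4aS,5S,6S)-6-(tert-butyldimethylsilyloxy)-5-ethenyl-4a-methyl-4-oxo-4,4a,5,6,7,8-hexahydronaphthalene-1-carboxylate (key-step product; vinyl and C20 cis, silyloxy trans to vinyl) | C=C[C@@H]1[C@@H](O[Si](C)(C)C(C)(C)C)CCC2=C(C(=O)OC)C=CC(=O)[C@@]12C | intermediate
16 | methyl (4aS,5S,6S)-6-(tert-butyldimethylsilyloxy)-5-ethenyl-4a-methyl-4-oxo-2,3,4,4a,5,6,7,8-octahydronaphthalene-1-carboxylate | C=C[C@@H]1[C@@H](O[Si](C)(C)C(C)(C)C)CCC2=C(C(=O)OC)CCC(=O)[C@@]12C | intermediate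
17 | methyl (4S,4aS,5S,6S)-6-(tert-butyldimethylsilyloxy)-5-ethenyl-4-hydroxy-4a-methyl-2,3,4,4a,5,6,7,8-octahydronaphthalene-1-carboxylate | C=C[C@@H]1[C@@H](O[Si](C)(C)C(C)(C)C)CCC2=C(C(=O)OC)CC[C@H](O)[C@@]12C | intermediate
18 | dilithium C1 alkoxide and C4 ester enolate of the trans-fused decalin (C5–H anti to C20) | C=C[C@@H]1[C@@H](O[Si](C)(C)C(C)(C)C)CC[C@H]2[C@@]1(C)[C@@H](O[Li])CCC2=C(OC)O[Li] | intermediate (not isolated)
19 | methyl (1R,4S,4aR,5S,6S,8aS)-6-(tert-butyldimethylsilyloxy)-5-ethenyl-4-hydroxy-1,4a-dimethyldecahydronaphthalene-1-carboxylate | C=C[C@@H]1[C@@H](O[Si](C)(C)C(C)(C)C)CC[C@H]2[C@@]1(C)[C@@H](O)CC[C@@]2(C)C(=O)OC | intermediate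
20 | methyl (1R,4S,4aR,5S,6S,8aS)-4-acetoxy-6-(tert-butyldimethylsilyloxy)-5-ethenyl-1,4a-dimethyldecahydronaphthalene-1-carboxylate | C=C[C@@H]1[C@@H](O[Si](C)(C)C(C)(C)C)CC[C@H]2[C@@]1(C)[C@@H](OC(C)=O)CC[C@@]2(C)C(=O)OC | intermediate
21 | 9-borabicyclo[3.3.1]nonan-9-yl adduct at C12 of 20 (B-alkyl-9-BBN) | C(C[C@@H]1[C@@H](O[Si](C)(C)C(C)(C)C)CC[C@H]2[C@@]1(C)[C@@H](OC(C)=O)CC[C@@]2(C)C(=O)OC)B3C4CCCC3CCC4 | intermediate (not isolated)
22 | methyl (1R,4S,4aR,5S,6S,8aS)-4-acetoxy-6-(tert-butyldimethylsilyloxy)-5-(2-hydroxyethyl)-1,4a-dimethyldecahydronaphthalene-1-carboxylate | OCC[C@@H]1[C@@H](O[Si](C)(C)C(C)(C)C)CC[C@H]2[C@@]1(C)[C@@H](OC(C)=O)CC[C@@]2(C)C(=O)OC | intermediate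
23 | methyl (1R,4S,4aR,5S,6S,8aS)-4-acetoxy-6-hydroxy-5-(2-hydroxyethyl)-1,4a-dimethyldecahydronaphthalene-1-carboxylate | OCC[C@@H]1[C@@H](O)CC[C@H]2[C@@]1(C)[C@@H](OC(C)=O)CC[C@@]2(C)C(=O)OC | intermediate
24 | methyl (1R,4S,4aR,5S,8aS)-4-acetoxy-1,4a-dimethyl-6-oxo-5-(2-oxoethyl)decahydronaphthalene-1-carboxylate | O=CC[C@@H]1C(=O)CC[C@H]2[C@@]1(C)[C@@H](OC(C)=O)CC[C@@]2(C)C(=O)OC | intermediate
25 | 2-(triphenyl-λ5-phosphanylidene)propanal | CC(C=O)=P(c1ccccc1)(c1ccccc1)c1ccccc1 | starting material
26 | methyl (1R,4S,4aR,5S,8aS)-4-acetoxy-1,4a-dimethyl-5-[(2E)-3-methyl-4-oxobut-2-enyl]-6-oxodecahydronaphthalene-1-carboxylate | O=C/C(C)=C/C[C@@H]1C(=O)CC[C@H]2[C@@]1(C)[C@@H](OC(C)=O)CC[C@@]2(C)C(=O)OC | intermediate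
27 | methyl (1R,4S,4aS,5R,8aS)-4-acetoxy-1,4a-dimethyl-6-methylidene-5-[(2E)-3-methylpenta-2,4-dienyl]decahydronaphthalene-1-carboxylate (labdane centres 1S,4R,5S,9R,10S) | C=C/C(C)=C/C[C@@H]1C(=C)CC[C@H]2[C@@]1(C)[C@@H](OC(C)=O)CC[C@@]2(C)C(=O)OC | target

Total step count: 18. Longest linear sequence: 18 steps (1 to 27); compounds 4, 7 and 25 enter as purchased reagents.

Steps most likely to fail

Step 9. The allyl complex may be intercepted at the ester-bearing para carbon C4 or, between two molecules, at the phenoxide oxygen. The α-silyloxy branch may slow ionisation or weaken the facial preference of the catalyst. The arene may also add through its other face and give the trans vinyl/methyl isomer. Fallback: starting from 14, the closure is run as a Tsuji–Trost allylic dearomatization under zerovalent palladium catalysis (Pd2(dba)3, 1,2-bis(diphenylphosphino)ethane, K2CO3, THF, rt), a known reaction of phenols with tethered allyl carbonates. Ring size alone then directs attack to C9. Because the two faces of the palladium allyl complex interconvert through the unsubstituted C12 terminus, the (8S) stereocentre, not the catalyst, relays the configuration to C9 and C10 through the same all-equatorial chair (Curtin–Hammett control). The product is again 15, where the route is rejoined; no new compound arises.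

Step 10. Hydride may be delivered in part to C5 (1,6-reduction), or the dienone may dimerise or be over-reduced before C2=C3 is cleanly saturated. Fallback: starting from 15, excess 9-BBN (THF, 0 to 40 °C) reduces the C1 ketone in the 1,2 sense from the face opposite C20 and hydroborates the vinyl group. Buffered peroxide work-up should give the dienol diol methyl (4S,4aS,5S,6S)-6-(tert-butyldimethylsilyloxy)-4-hydroxy-5-(2-hydroxyethyl)-4a-methyl-4,4a,5,6,7,8-hexahydronaphthalene-1-carboxylate F1. Hydrogenation over RhCl(PPh3)3 (H2, benzene) should saturate only the disubstituted C2=C3 and give the octahydro diol methyl (4S,4aS,5S,6S)-6-(tert-butyldimethylsilyloxy)-4-hydroxy-5-(2-hydroxyethyl)-4a-methyl-2,3,4,4a,5,6,7,8-octahydronaphthalene-1-carboxylate F2. After both hydroxyls are converted into lithium alkoxides (LiNH2), reductive methylation as in step 12 with one equivalent of t-BuOH should give methyl (1R,4S,4aR,5S,6S,8aS)-6-(tert-butyldimethylsilyloxy)-4-hydroxy-5-(2-hydroxyethyl)-1,4a-dimethyldecahydronaphthalene-1-carboxylate F3. Ac2O and DMAP give the diacetate methyl (1R,4S,4aR,5S,6S,8aS)-4-acetoxy-5-(2-acetoxyethyl)-6-(tert-butyldimethylsilyloxy)-1,4a-dimethyldecahydronaphthalene-1-carboxylate F4. K2CO3 in MeOH at 0 °C then cleaves only the unhindered primary acetate, which returns the route at 22.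

Step 12. The enolate may be protonated before it is methylated, the ester may be over-reduced, or the C1 alkoxide may be O-methylated. Fallback: reduction and alkylation are separated. Starting from 17, Li in NH3/THF followed by NH4Cl should give the saturated trans-fused hydroxy ester methyl (4S,4aR,5S,6S,8aR)-6-(tert-butyldimethylsilyloxy)-5-ethenyl-4-hydroxy-4a-methyldecahydronaphthalene-1-carboxylate F5 (epimers at the ester-bearing carbon). LDA (2.2 equiv, THF, −78 °C) and then MeI methylate its ester enolate from the same equatorial face, and the route is rejoined at 19.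

Further compounds
F0 | step 9 | none | none
F1 | step 10 | methyl (4S,4aS,5S,6S)-6-(tert-butyldimethylsilyloxy)-4-hydroxy-5-(2-hydroxyethyl)-4a-methyl-4,4a,5,6,7,8-hexahydronaphthalene-1-carboxylate | OCC[C@@H]1[C@@H](O[Si](C)(C)C(C)(C)C)CCC2=C(C(=O)OC)C=C[C@H](O)[C@@]12C
F2 | step 10 | methyl (4S,4aS,5S,6S)-6-(tert-butyldimethylsilyloxy)-4-hydroxy-5-(2-hydroxyethyl)-4a-methyl-2,3,4,4a,5,6,7,8-octahydronaphthalene-1-carboxylate | OCC[C@@H]1[C@@H](O[Si](C)(C)C(C)(C)C)CCC2=C(C(=O)OC)CC[C@H](O)[C@@]12C
F3 | step 10 | methyl (1R,4S,4aR,5S,6S,8aS)-6-(tert-butyldimethylsilyloxy)-4-hydroxy-5-(2-hydroxyethyl)-1,4a-dimethyldecahydronaphthalene-1-carboxylate | OCC[C@@H]1[C@@H](O[Si](C)(C)C(C)(C)C)CC[C@H]2[C@@]1(C)[C@@H](O)CC[C@@]2(C)C(=O)OC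
F4 | step 10 | methyl (1R,4S,4aR,5S,6S,8aS)-4-acetoxy-5-(2-acetoxyethyl)-6-(tert-butyldimethylsilyloxy)-1,4a-dimethyldecahydronaphthalene-1-carboxylate | CC(=O)OCC[C@@H]1[C@@H](O[Si](C)(C)C(C)(C)C)CC[C@H]2[C@@]1(C)[C@@H](OC(C)=O)CC[C@@]2(C)C(=O)OC
F5 | step 12 | methyl (4S,4aR,5S,6S,8aR)-6-(tert-butyldimethylsilyloxy)-5-ethenyl-4-hydroxy-4a-methyldecahydronaphthalene-1-carboxylate (epimers at the ester-bearing carbon) | C=C[C@@H]1[C@@H](O[Si](C)(C)C(C)(C)C)CC[C@H]2[C@@]1(C)[C@@H](O)CCC2C(=O)OC
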